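**Retrosynthetic overview**

1. The strategy rests on ketal carbon C2 of the chromanone ring. It carries ring oxygen O1, the dihydrofuran oxygen (the flavan 7-oxygen), C3 and a 4-hydroxyphenyl ring, so it is a 4-hydroxybenzylic carbon. Cutting its bond to the flavan 7-oxygen (ring O–C2–C3–C8–C7 of the flavan) leads to the C2–H compound 21, a trans-3-(flavan-8-yl)flavanone.
2. Forward, the dihydrofuran ring is closed last by anodic dehydrogenation of 21 through a p-quinone methide, with C3 dictating the new C2 (cis fusion only). Hydrogenolysis of four benzyl ethers then gives the target.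
3. 21 comes from deoxybenzoin 17 and 4-(methoxymethoxy)benzaldehyde by Knoevenagel/oxa-Michael closure of the chromanone ring (trans by equilibration). The (2S,3R) diastereomer is taken by chromatography and the other trans diastereomer is resubmitted. This replaces a catalytic aryl addition to the 3-arylchromone, because chromones with a di-ortho-substituted aryl group at C3 are not established acceptors.
4. 17 comes from Negishi coupling of 3-iodochromone 13 with (R)-8-bromoflavan 10, followed by alkaline loss of the chromone C2 as formate.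
5. The (R)-flavan centre is set by rhodium-catalysed asymmetric 1,4-addition to chromone 5. Both halves start from phloroacetophenone. Ring order: flavan pyran ring, chromanone ring, dihydrofuran ring.

Key step: step 14

Remark (assumption): 20 and its (2R,3S)-trans diastereomer differ only in the sense of C2/C3 relative to the (R)-flavan centre and are taken to be separable on silica (assignment by ECD or by correlation with the final product); in step 4 the ligand antipode is the one that delivers 2R.

Step 1
Reactants: 1 2',4',6'-trihydroxyacetophenone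
Product: 2 1-[2,6-dihydroxy-4-(methoxymethoxy)phenyl]ethan-1-one
Conditions: MOMCl (1.0 equiv), i-Pr2NEt (1.2 equiv), THF/CH2Cl2, 0 °C
Reagents that add atoms: chloromethyl methyl ether, COCCl
Why: Williamson-type O-alkylation; the 4'-hydroxyl is the only one not hydrogen-bonded to the acetyl group and the most acidic, so one equivalent of MOMCl should alkylate it selectively.

Step 2
Reactants: 2 1-[2,6-dihydroxy-4-(methoxymethoxy)phenyl]ethan-1-one
Product: 3 1-[2-(benzyloxy)-6-hydroxy-4-(methoxymethoxy)phenyl]ethan-1-one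
Conditions: BnBr (1.05 equiv), K2CO3, DMF, rt
Reagents that add atoms: benzyl bromide, BrCc1ccccc1
Why: Williamson etherification; once one ortho-hydroxyl is benzylated the other is locked in a strong hydrogen bond to the carbonyl group and should stay free.

Step 3
Reactants: 3 1-[2-(benzyloxy)-6-hydroxy-4-(methoxymethoxy)phenyl]ethan-1-one
Product: 5 5-(benzyloxy)-7-(methoxymethoxy)-4H-chromen-4-one, via enaminone 4 (not isolated)
Conditions: Me2NCH(OMe)2 (3 equiv), toluene, 95 °C; then 1 M aq. HCl/CH2Cl2, rt
Reagents that add atoms: N,N-dimethylformamide dimethyl acetal, COC(OC)N(C)C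
Why: enaminone formation from the methyl ketone followed by acid-promoted addition–elimination ring closure (loss of dimethylamine) is the standard chromone synthesis, and dilute acid at room temperature should spare the MOM ether.

Step 4
Reactants: 5 5-(benzyloxy)-7-(methoxymethoxy)-4H-chromen-4-one; 6 4-(benzyloxy)phenylboronic acid
Product: 7 (2R)-5-(benzyloxy)-2-[4-(benzyloxy)phenyl]-7-(methoxymethoxy)chroman-4-one
Conditions: [Rh(OH)(cod)]2 (2.5 mol %), (R)- or (S)-MeO-F12-BIPHEP [6,6'-dimethoxy-2,2'-bis{bis(3,4,5-trifluorophenyl)phosphino}biphenyl, 6 mol %, antipode giving 2R], 6 (2.5 equiv), toluene/H2O, 40 °C, no added base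
Reagents that add atoms: none
Why: Hayashi–Miyaura rhodium-catalysed asymmetric 1,4-addition of an arylboronic acid to a chromone, a known route to 5,7-dioxygenated flavanones; the chiral diphosphine fixes the face of aryl transfer to C2, and base-free conditions avoid ring opening of the flavanone.

Step 5
Reactants: 7 (2R)-5-(benzyloxy)-2-[4-(benzyloxy)phenyl]-7-(methoxymethoxy)chroman-4-one
Product: 8 (2R)-5-(benzyloxy)-2-[4-(benzyloxy)phenyl]-7-(methoxymethoxy)chroman-4-ol (C4 epimers)
Conditions: NaBH4, THF/MeOH, 0 °C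
Reagents that add atoms: none
Why: borohydride 1,2-reduction of the aryl ketone; C2 is untouched and the new C4 centre is removed in the next step, so its configuration does not matter.

Step 6
Reactants: 8 (2R)-5-(benzyloxy)-2-[4-(benzyloxy)phenyl]-7-(methoxymethoxy)chroman-4-ol
Product: 9 (2R)-5-(benzyloxy)-2-[4-(benzyloxy)phenyl]-7-(methoxymethoxy)chromane
Conditions: Et3SiH (3 equiv), TFA (2 equiv), CH2Cl2, −40 to −20 °C
Reagents that add atoms: none
Why: ionic hydrogenation; the 4-hydroxyl ionises under very mild acid because the cation is a 2,4,6-trioxygenated benzylic one, the silane delivers hydride, and at low temperature with little acid the MOM ether and the C2–O bond should survive, so C2 stays R.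

Step 7
Reactants: 9 (2R)-5-(benzyloxy)-2-[4-(benzyloxy)phenyl]-7-(methoxymethoxy)chromane
Product: 10 (2R)-5-(benzyloxy)-2-[4-(benzyloxy)phenyl]-8-bromo-7-(methoxymethoxy)chromane
Conditions: NBS (1.0 equiv), CH2Cl2, −78 to −20 °C, dark
Reagents that add atoms: N-bromosuccinimide, O=C1CCC(=O)N1Br
Why: electrophilic aromatic bromination; in 5,7-di-O-protected flavans C8 (between the ring oxygen and O7) reacts in preference to C6 (between two bulky ethers), as is known for benzylated flavan-3-ols, and the position is to be confirmed by NOE.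

Step 8
Reactants: 1 2',4',6'-trihydroxyacetophenone
Product: 11 1-[2,4-bis(benzyloxy)-6-hydroxyphenyl]ethan-1-one
Conditions: BnBr (2.1 equiv), K2CO3, DMF, rt
Reagents that add atoms: benzyl bromide, BrCc1ccccc1
Why: Williamson etherification; two hydroxyls are benzylated and the last ortho-hydroxyl, hydrogen-bonded to the carbonyl group, should remain free.

Step 9
Reactants: 11 1-[2,4-bis(benzyloxy)-6-hydroxyphenyl]ethan-1-one
Product: 13 5,7-bis(benzyloxy)-3-iodo-4H-chromen-4-one, via enaminone 12 (not isolated)
Conditions: Me2NCH(OMe)2, 95 °C; then I2 (1.5 equiv), CHCl3, rt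
Reagents that add atoms: N,N-dimethylformamide dimethyl acetal, COC(OC)N(C)C; iodine, [I][I]
Why: enaminone formation followed by iodine-induced cyclisation (iodination of the enaminone α-carbon, ring closure, loss of dimethylamine) is the standard preparation of 3-iodochromones.

Step 10
Reactants: 10 (2R)-5-(benzyloxy)-2-[4-(benzyloxy)phenyl]-8-bromo-7-(methoxymethoxy)chromane; 13 5,7-bis(benzyloxy)-3-iodo-4H-chromen-4-one
Product: 16 5,7-bis(benzyloxy)-3-[(2R)-5-(benzyloxy)-2-(4-benzyloxyphenyl)-7-(methoxymethoxy)chroman-8-yl]-4H-chromen-4-one, via aryllithium 14 (not isolated), via arylzinc chloride 15 (not isolated)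
Conditions: n-BuLi (1.05 equiv), THF, −78 °C; ZnCl2 (1.1 equiv), −78 °C to rt; then 13, Pd2(dba)3 (2.5 mol %), SPhos (10 mol %), THF, 55 °C
Reagents that add atoms: none
Why: bromine–lithium exchange, transmetalation to zinc and Negishi coupling; SPhos-ligated palladium is known to couple di-ortho-substituted arylzinc reagents, the vinylic iodide of the chromone adds oxidatively with ease, and no stereocentre is touched.

Step 11
Reactants: 16 5,7-bis(benzyloxy)-3-[(2R)-5-(benzyloxy)-2-(4-benzyloxyphenyl)-7-(methoxymethoxy)chroman-8-yl]-4H-chromen-4-one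
Product: 17 1-[2,4-bis(benzyloxy)-6-hydroxyphenyl]-2-[(2R)-5-(benzyloxy)-2-(4-benzyloxyphenyl)-7-(methoxymethoxy)chroman-8-yl]ethan-1-one
Conditions: KOH (aq, 10 equiv), EtOH/dioxane, reflux; then AcOH to pH 6
Reagents that add atoms: none
Why: alkaline cleavage of an isoflavone-type chromone (hydroxide addition at C2, ring opening, retro-Claisen loss of formate) frees the 2'-hydroxydeoxybenzoin, while benzyl and MOM ethers and the flavan are inert to base.

Step 12
Reactants: 17 1-[2,4-bis(benzyloxy)-6-hydroxyphenyl]-2-[(2R)-5-(benzyloxy)-2-(4-benzyloxyphenyl)-7-(methoxymethoxy)chroman-8-yl]ethan-1-one; 18 4-(methoxymethoxy)benzaldehyde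
Product: 20 (2S,3R)-5,7-bis(benzyloxy)-3-[(2R)-5-(benzyloxy)-2-(4-benzyloxyphenyl)-7-(methoxymethoxy)chroman-8-yl]-2-[4-(methoxymethoxy)phenyl]chroman-4-one (2,3-trans), via α-aryl chalcone 19 (not isolated)
Conditions: 18 (1.5 equiv), piperidine (1 equiv), toluene, reflux (Dean–Stark); chromatography on silica; the co-formed (2R,3S)-trans diastereomer is resubmitted to piperidine/toluene at reflux
Reagents that add atoms: none
Why: Knoevenagel condensation at the activated methylene followed by 6-endo oxa-Michael ring closure is the established synthesis of 2,3-diarylchroman-4-ones; under these equilibrating conditions C2 and C3 should end up trans (both aryl groups equatorial), and because the remote (R)-flavan centre gives no facial bias the (2R,3S)-trans diastereomer is expected alongside 20, so 20 is taken by chromatography while the other diastereomer, on resubmission, reopens by retro-oxa-Michael reaction to chalcone 19 and closes again to both.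

Step 13
Reactants: 20 (2S,3R)-5,7-bis(benzyloxy)-3-[(2R)-5-(benzyloxy)-2-(4-benzyloxyphenyl)-7-(methoxymethoxy)chroman-8-yl]-2-[4-(methoxymethoxy)phenyl]chroman-4-one
Product: 21 (2S,3R)-5,7-bis(benzyloxy)-3-[(2R)-5-(benzyloxy)-2-(4-benzyloxyphenyl)-7-hydroxychroman-8-yl]-2-(4-hydroxyphenyl)chroman-4-one (2,3-trans)
Conditions: NaHSO4·SiO2, CH2Cl2, rt
Reagents that add atoms: none
Why: acid-catalysed acetal cleavage of the two phenolic MOM ethers on a mild solid acid; benzyl ethers, the flavan and the trans ketone (the thermodynamic C3 epimer) should be stable, and no base is used that could reopen the pyranone ring.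

Step 14
Reactants: 21 (2S,3R)-5,7-bis(benzyloxy)-3-[(2R)-5-(benzyloxy)-2-(4-benzyloxyphenyl)-7-hydroxychroman-8-yl]-2-(4-hydroxyphenyl)chroman-4-one
Product: 23 tetra-O-benzyl ketal (target skeleton with benzyl ethers on chromanone O5 and O7 and on flavan O5 and O4'; free 4-hydroxyphenyl on the ketal carbon; 2S,3S cis-fused; flavan 2R), via quinone methide 22 (not isolated)
Conditions: graphite anode, Pt cathode, undivided cell, constant current (2 mA cm−2, 2.1 F mol−1), n-Bu4NPF6 (0.1 M), 2,6-lutidine (3 equiv), HFIP/CH2Cl2 (1:3), 0 °C, 5 mM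
Reagents that add atoms: none
Why: Proposed new method: the 4-hydroxyphenyl ring of 21 is oxidised at the anode by two electrons and, with 2,6-lutidine as proton acceptor, loses the phenolic proton and the C2–H (benzylic, α to O1 and free to align with the ring π system), which gives p-quinone methide 22, in HFIP in equilibrium with the O1-stabilised C2 oxocarbenium ion; the flavan 7-hydroxyl adds to C2 and the phenol is restored. The closest known reaction types are the anodic, DDQ or Ag2O generation of p-quinone methides from 4-alkylphenols with oxygen trapping and the dehydrogenative closure of 2'-hydroxyisoflavans to pterocarpans. The dihydrofuran ring closes 5-exo-trig onto the exocyclic C2=C1' bond of 22. The new quaternary C2 is controlled by C3 alone: C2 is planar in 22 and the five-membered ring can only be cis-fused, so the oxygen enters on the face of the C3–C8 bond and 3R in 21 becomes (2S,3S) in 23. The step needs the oxidation to end at C2 and not in flavan ring A, and it needs ring closure to outrun loss of the C3 proton from 22 (which would give the 3-arylflavone and erase C3); in the substrate the C3–H lies near the plane of the di-ortho-substituted flavan ring and cannot be lost from an oxidised ring A, phenol/phenoxyl hydrogen exchange and a 1,5-hydrogen shift from C2–H to a flavan 7-oxyl radical lead either initial oxidation site to the same C2 cation, and the 7-hydroxyl sits one bond rotation from C2 while the only base present is hindered and weak. Product 23 has no benzylic C2–H and no free flavan phenol, so it should be harder to oxidise than 21 and survive when the charge is limited to about 2 F/mol.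

Step 15
Reactants: 23 tetra-O-benzyl ketal
Product: 24 CNP0179743.1 (target)
Conditions: H2 (1 atm), 10% Pd/C, EtOAc/MeOH, rt, stopped at full debenzylation
Reagents that add atoms: none
Why: hydrogenolysis of aryl benzyl ethers under neutral conditions; at atmospheric pressure the fully substituted ketal carbon, the flavan C2–O bond and the deactivated aryl ketone should remain intact and no stereocentre is touched.

**Compound list**

1 | 2',4',6'-trihydroxyacetophenone (phloroacetophenone) | CC(=O)c1c(O)cc(O)cc1O | starting material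
2 | 1-[2,6-dihydroxy-4-(methoxymethoxy)phenyl]ethan-1-one | CC(=O)c1c(O)cc(OCOC)cc1O | intermediate
3 | 1-[2-(benzyloxy)-6-hydroxy-4-(methoxymethoxy)phenyl]ethan-1-one | CC(=O)c1c(O)cc(OCOC)cc1OCc1ccccc1 | intermediate
4 | (E)-1-[2-(benzyloxy)-6-hydroxy-4-(methoxymethoxy)phenyl]-3-(dimethylamino)prop-2-en-1-one (not isolated) | CN(C)/C=C/C(=O)c1c(O)cc(OCOC)cc1OCc1ccccc1 | intermediate
5 | 5-(benzyloxy)-7-(methoxymethoxy)-4H-chromen-4-one | O=c1ccoc2cc(OCOC)cc(OCc3ccccc3)c12 | intermediate
6 | 4-(benzyloxy)phenylboronic acid | OB(O)c1ccc(OCc2ccccc2)cc1 | starting material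
7 | (2R)-5-(benzyloxy)-2-[4-(benzyloxy)phenyl]-7-(methoxymethoxy)chroman-4-one | COCOc1cc(OCc2ccccc2)c2c(c1)O[C@@H](c1ccc(OCc3ccccc3)cc1)CC2=O | intermediate
8 | (2R)-5-(benzyloxy)-2-[4-(benzyloxy)phenyl]-7-(methoxymethoxy)chroman-4-ol (C4 epimers) | COCOc1cc(OCc2ccccc2)c2c(c1)O[C@@H](c1ccc(OCc3ccccc3)cc1)CC2O | intermediate
9 | (2R)-5-(benzyloxy)-2-[4-(benzyloxy)phenyl]-7-(methoxymethoxy)chromane | COCOc1cc(OCc2ccccc2)c2c(c1)O[C@@H](c1ccc(OCc3ccccc3)cc1)CC2 | intermediate
10 | (2R)-5-(benzyloxy)-2-[4-(benzyloxy)phenyl]-8-bromo-7-(methoxymethoxy)chromane | COCOc1cc(OCc2ccccc2)c2c(c1Br)O[C@@H](c1ccc(OCc3ccccc3)cc1)CC2 | intermediate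
11 | 1-[2,4-bis(benzyloxy)-6-hydroxyphenyl]ethan-1-one | CC(=O)c1c(O)cc(OCc2ccccc2)cc1OCc1ccccc1 | intermediate
12 | (E)-1-[2,4-bis(benzyloxy)-6-hydroxyphenyl]-3-(dimethylamino)prop-2-en-1-one (not isolated) | CN(C)/C=C/C(=O)c1c(O)cc(OCc2ccccc2)cc1OCc1ccccc1 | intermediate
13 | 5,7-bis(benzyloxy)-3-iodo-4H-chromen-4-one | O=c1c(I)coc2cc(OCc3ccccc3)cc(OCc3ccccc3)c12 | intermediate
14 | 8-lithio derivative of flavan 9 (not isolated) | COCOc1cc(OCc2ccccc2)c2c(c1[Li])O[C@@H](c1ccc(OCc3ccccc3)cc1)CC2 | intermediate
15 | 8-(chlorozincio) derivative of flavan 9 (not isolated) | COCOc1cc(OCc2ccccc2)c2c(c1[Zn]Cl)O[C@@H](c1ccc(OCc3ccccc3)cc1)CC2 | intermediate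
16 | 5,7-bis(benzyloxy)-3-[(2R)-5-(benzyloxy)-2-(4-benzyloxyphenyl)-7-(methoxymethoxy)chroman-8-yl]-4H-chromen-4-one | O=c1c(-c2c(OCOC)cc(OCc3ccccc3)c3c2O[C@@H](c2ccc(OCc4ccccc4)cc2)CC3)coc2cc(OCc3ccccc3)cc(OCc3ccccc3)c12 | intermediate
17 | 1-[2,4-bis(benzyloxy)-6-hydroxyphenyl]-2-[(2R)-5-(benzyloxy)-2-(4-benzyloxyphenyl)-7-(methoxymethoxy)chroman-8-yl]ethan-1-one | O=C(Cc1c(OCOC)cc(OCc2ccccc2)c2c1O[C@@H](c1ccc(OCc3ccccc3)cc1)CC2)c1c(O)cc(OCc2ccccc2)cc1OCc1ccccc1 | intermediate
18 | 4-(methoxymethoxy)benzaldehyde | COCOc1ccc(C=O)cc1 | starting material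
19 | α-aryl chalcone: 1-[2,4-bis(benzyloxy)-6-hydroxyphenyl]-2-[(2R)-flavan-8-yl as in 17]-3-[4-(methoxymethoxy)phenyl]prop-2-en-1-one, alkene isomers (not isolated) | O=C(C(=Cc1ccc(OCOC)cc1)c1c(OCOC)cc(OCc2ccccc2)c2c1O[C@@H](c1ccc(OCc3ccccc3)cc1)CC2)c1c(O)cc(OCc2ccccc2)cc1OCc1ccccc1 | intermediate
20 | (2S,3R)-5,7-bis(benzyloxy)-3-[(2R)-5-(benzyloxy)-2-(4-benzyloxyphenyl)-7-(methoxymethoxy)chroman-8-yl]-2-[4-(methoxymethoxy)phenyl]chroman-4-one (2,3-trans) | O=C1c2c(OCc3ccccc3)cc(OCc3ccccc3)cc2O[C@H](c2ccc(OCOC)cc2)[C@H]1c1c(OCOC)cc(OCc2ccccc2)c2c1O[C@@H](c1ccc(OCc3ccccc3)cc1)CC2 | intermediate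
21 | (2S,3R)-5,7-bis(benzyloxy)-3-[(2R)-5-(benzyloxy)-2-(4-benzyloxyphenyl)-7-hydroxychroman-8-yl]-2-(4-hydroxyphenyl)chroman-4-one (key-step precursor) | O=C1c2c(OCc3ccccc3)cc(OCc3ccccc3)cc2O[C@H](c2ccc(O)cc2)[C@H]1c1c(O)cc(OCc2ccccc2)c2c1O[C@@H](c1ccc(OCc3ccccc3)cc1)CC2 | intermediate
22 | p-quinone methide of 21: C2 doubly bonded to a 4-oxocyclohexa-2,5-dienylidene ring, C3 unchanged (not isolated) | O=C1c2c(OCc3ccccc3)cc(OCc3ccccc3)cc2OC(=C2C=CC(=O)C=C2)[C@H]1c1c(O)cc(OCc2ccccc2)c2c1O[C@@H](c1ccc(OCc3ccccc3)cc1)CC2 | intermediate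
23 | tetra-O-benzyl ketal: target skeleton with benzyl ethers on chromanone O5 and O7, flavan O5 and flavan O4'; free 4-hydroxyphenyl on the ketal carbon; (2S,3S), flavan (2R) | O=C1c2c(OCc3ccccc3)cc(OCc3ccccc3)cc2O[C@@]2(c3ccc(O)cc3)Oc3cc(OCc4ccccc4)c4c(c3[C@@H]12)O[C@@H](c1ccc(OCc3ccccc3)cc1)CC4 | intermediate
24 | CNP0179743.1: (2S,3S)-cis-fused ketal, flavan (2R), six free phenols | O=C1c2c(O)cc(O)cc2O[C@@]2(c3ccc(O)cc3)Oc3cc(O)c4c(c3[C@@H]12)O[C@@H](c1ccc(O)cc1)CC4 | target

**Step count and risks**

Total step count: 15. Longest linear sequence: 13 steps (steps 1–7, then 10–15); steps 8–9 form the second branch.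

Steps most likely to fail:

Step 14 (the proposed new method). What may go wrong: the first electron may be taken from the electron-rich flavan ring A, followed by radical coupling at its free C6 position. Quinone methide 22 may also lose the C3 proton before the oxygen closes the ring, which aromatises the pyranone to the 3-arylflavone and erases C3. Fallback with known chemistry, setting out from deoxybenzoin 17 and coming back at target 24: 17 is aroylated with 4-(benzyloxy)benzoyl chloride (K2CO3, acetone, reflux). O-acylation, Baker–Venkataraman acyl shift and cyclodehydration, the classical 2-arylisoflavone synthesis, should give the 2,3-diarylchromone F1. NaHSO4·SiO2 removes the MOM group to give the flavan 7-phenol F2. TBSOTf/2,6-lutidine in CH2Cl2 converts the chromone into its 4-silyloxyflavylium ion, which takes up the neighbouring flavan 7-oxygen at C2 in the way flavylium ions add water and alcohols, giving the ketal silyl enol ether F3. HF·pyridine then protonates C3 (the ring fusion can only be cis) and should give the penta-O-benzyl (2S,3S)-ketal F4 together with its (2R,3R) isomer F5, since the remote flavan centre does not bias the face of C2. After chromatographic separation, hydrogenolysis of F4 as in step 15 gives 24. The price is the loss of the C3 relay.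

Step 12. What may go wrong: there is no facial selectivity from the remote flavan centre, so both trans diastereomers form and may co-elute, and the condensation at the doubly hindered methylene may be slow. Fallback, setting out from deoxybenzoin 17 and coming back at 23: step 12 is run without separation, so that 20 is carried on together with the (2R,3S)-trans diastereomer F6. The mixture is taken through steps 13 and 14, in which F6 gives the (2R,3S)-diol F7 and then the (2R,3R)-ketal F8. The separation is moved to the rigid pentacyclic ketals 23 and F8, where the new stereocentres sit directly on the flavan ring and the two isomers differ much more in shape. Recycling of the unwanted isomer is given up.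

Step 15. What may go wrong: hydrogenolysis of the benzylic C–O bonds at the ketal carbon or at flavan C2, or reduction of the ketone, may compete with O-debenzylation. Fallback, setting out from 23 and coming back at 24: Lewis-acid dealkylation in place of hydrogenolysis, with BCl3 and pentamethylbenzene as benzyl-cation scavenger in CH2Cl2 at −78 °C; no new compound is made.

**Further compounds**

F1 | step 14 | 5,7-bis(benzyloxy)-2-(4-benzyloxyphenyl)-3-[(2R)-5-(benzyloxy)-2-(4-benzyloxyphenyl)-7-(methoxymethoxy)chroman-8-yl]-4H-chromen-4-one | O=c1c(-c2c(OCOC)cc(OCc3ccccc3)c3c2O[C@@H](c2ccc(OCc4ccccc4)cc2)CC3)c(-c2ccc(OCc3ccccc3)cc2)oc2cc(OCc3ccccc3)cc(OCc3ccccc3)c12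
F2 | step 14 | 7-hydroxyflavan analogue of F1 (MOM removed) | O=c1c(-c2c(O)cc(OCc3ccccc3)c3c2O[C@@H](c2ccc(OCc4ccccc4)cc2)CC3)c(-c2ccc(OCc3ccccc3)cc2)oc2cc(OCc3ccccc3)cc(OCc3ccccc3)c12
F3 | step 14 | penta-O-benzyl ketal as its 4-(tert-butyldimethylsilyl) enol ether, C3=C4 (both ketal epimers) | CC(C)(C)[Si](C)(C)OC1=C2c3c(cc(OCc4ccccc4)c4c3O[C@@H](c3ccc(OCc5ccccc5)cc3)CC4)OC2(c2ccc(OCc3ccccc3)cc2)Oc2cc(OCc3ccccc3)cc(OCc3ccccc3)c12
F4 | step 14 | penta-O-benzyl (2S,3S)-ketal (23 with the 4-hydroxyphenyl group also benzylated) | O=C1c2c(OCc3ccccc3)cc(OCc3ccccc3)cc2O[C@@]2(c3ccc(OCc4ccccc4)cc3)Oc3cc(OCc4ccccc4)c4c(c3[C@@H]12)O[C@@H](c1ccc(OCc3ccccc3)cc1)CC4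
F5 | step 14 | penta-O-benzyl (2R,3R)-ketal, diastereomer of F4 | O=C1c2c(OCc3ccccc3)cc(OCc3ccccc3)cc2O[C@]2(c3ccc(OCc4ccccc4)cc3)Oc3cc(OCc4ccccc4)c4c(c3[C@H]12)O[C@@H](c1ccc(OCc3ccccc3)cc1)CC4
F6 | step 12 | (2R,3S)-trans diastereomer of 20 (flavan 2R, both MOM ethers in place) | O=C1c2c(OCc3ccccc3)cc(OCc3ccccc3)cc2O[C@@H](c2ccc(OCOC)cc2)[C@@H]1c1c(OCOC)cc(OCc2ccccc2)c2c1O[C@@H](c1ccc(OCc3ccccc3)cc1)CC2
F7 | step 12 | (2R,3S)-trans diol, diastereomer of 21 | O=C1c2c(OCc3ccccc3)cc(OCc3ccccc3)cc2O[C@@H](c2ccc(O)cc2)[C@@H]1c1c(O)cc(OCc2ccccc2)c2c1O[C@@H](c1ccc(OCc3ccccc3)cc1)CC2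
F8 | step 12 | tetra-O-benzyl (2R,3R)-ketal, diastereomer of 23 | O=C1c2c(OCc3ccccc3)cc(OCc3ccccc3)cc2O[C@]2(c3ccc(O)cc3)Oc3cc(OCc4ccccc4)c4c(c3[C@H]12)O[C@@H](c1ccc(OCc3ccccc3)cc1)CC4
F0 | step 15 | none | none
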